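**Plan**
Atoms carry the numbers of their order in the target SMILES (C1 to O32); ring A = C2, O4, C5, C7, C8, C9; ring B = C9–C10–C11–C12–C21–C22.
Cuts, last to first: the C5 carbonyl and C31–O32 (late oxidations), C18–C20 (enolate alkylation, ring C), C14–C31 with C25–C30 (intramolecular Diels–Alder, ring E and the γ-lactone), C18–C25 and C13–C14 (ring D), C12–C21 with O–C23 (ring-contracting ester-enolate Claisen, ring B), then the C13–O23 lactone bond, C11–C12, C9–C10 and C9–C22.
Forward order: ring A, carried as its 3,6-dihydro-2H-pyran (C5 = CH2), then the eight-membered lactone, ring B (step 16), ring D (step 22), ring E with the γ-lactone (step 27), ring C (step 29), and the two oxidations.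
Feature: in ring B the quaternary C12 and C21 are vicinal and C21 adjoins C22, so C13–C12–C21–C22=C23 (methyl carbinol read as a methylene) is a γ,δ-unsaturated acid. Joining C13 to C23 through oxygen gives an eight-membered allylic lactone that contracts to ring B; C12 carries a tert-butyl ester (later C25), which makes the lactone a malonate.
Stereochemistry: C9 from a CBS carbinol by Claisen chirality transfer; C12 and C21 from the key step; C22 by lactonisation from C25; C14 and C25 by the Diels–Alder facial choice; C18 by the tether; C30 and C31 by silyl-copper addition and retentive oxidation.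

Key step: step 16

Assumption: the CBS reduction of step 8 is assigned by the usual model with the dienyl side of the ketone as the large group; if it delivers the other carbinol, the (S)-catalyst is used instead.

**Route**

Step 1
Reactants: 1 but-2-yne-1,4-diol
Product: 2 4-[(4-methoxybenzyl)oxy]but-2-yn-1-ol
Conditions: NaH (1 equiv), 4-methoxybenzyl chloride, Bu4NI (cat.), THF, 0 °C to rt, diol in threefold excess
Reagents that add atoms: 4-methoxybenzyl chloride, COc1ccc(CCl)cc1
Why: Williamson etherification of the mono-alkoxide of a symmetric diol used in excess should give the mono-ether, which masks the C23 oxygen with a group that is later removed oxidatively.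

Step 2
Reactants: 2 4-[(4-methoxybenzyl)oxy]but-2-yn-1-ol
Product: 4 (Z)-3-iodo-4-[(4-methoxybenzyl)oxy]but-2-en-1-ol, via cyclic alkenylalanate 3 (not isolated)
Conditions: NaAlH2(OCH2CH2OMe)2, THF, 0 °C; then I2, −78 °C
Reagents that add atoms: iodine, II
Why: Hydroxyl-directed trans-hydroalumination of the propargylic alcohol puts hydride on C21 and aluminium on C22 within a five-membered alanate, and iododealumination with retention should leave iodine cis to C20, the geometry that becomes the (E)-alkylidene.

Step 3
Reactants: 4 (Z)-3-iodo-4-[(4-methoxybenzyl)oxy]but-2-en-1-ol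
Product: 5 (Z)-tert-butyl{[3-iodo-4-(4-methoxybenzyloxy)but-2-en-1-yl]oxy}diphenylsilane
Conditions: t-BuPh2SiCl, imidazole, DMF, rt
Reagents that add atoms: tert-butyl(chloro)diphenylsilane, CC(C)(C)[Si](Cl)(c1ccccc1)c1ccccc1
Why: Silylation of the primary alcohol gives a C20 ether robust enough for the aqueous acid of steps 7 and 25 and the bases used up to step 27.

Step 4
Reactants: 6 3-hydroxy-3-methylbutan-2-one; 7 ethyl diazoacetate
Product: 8 ethyl 2-[(2-methyl-3-oxobutan-2-yl)oxy]acetate
Conditions: Rh2(OAc)4 (1 mol %), CH2Cl2, rt, slow addition of 7 to excess 6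
Reagents that add atoms: none
Why: Rhodium-carbenoid O–H insertion etherifies the hindered tertiary alcohol under neutral conditions, where a base-mediated alkylation of this enolisable hydroxy ketone would suffer aldol side reactions.

Step 5
Reactants: 8 ethyl 2-[(2-methyl-3-oxobutan-2-yl)oxy]acetate
Product: 9 2,2-dimethyl-2H-pyran-3,5(4H,6H)-dione
Conditions: KOtBu (2.2 equiv), THF, 0 °C to rt; then 1 M HCl
Reagents that add atoms: none
Why: Intramolecular Claisen (Dieckmann-type) condensation of the methyl ketone enolate onto the ester closes the only possible six-membered ring and is driven by formation of the dione enolate.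

Step 6
Reactants: 9 2,2-dimethyl-2H-pyran-3,5(4H,6H)-dione
Product: 10 5-methoxy-2,2-dimethyl-2H-pyran-3(6H)-one
Conditions: MeOH, p-TsOH (cat.), benzene, reflux with removal of water
Reagents that add atoms: methanol, CO
Why: Acid-catalysed enol etherification should occur at the carbonyl remote from the gem-dimethyl carbon, as with 4,4-dimethylcyclohexane-1,3-dione, leaving the hindered C9 carbonyl as the ketone.

Step 7
Reactants: 5 (Z)-alkenyl iodide; 10 5-methoxy-2,2-dimethyl-2H-pyran-3(6H)-one
Product: 13 ring A dienone with the (E)-alkenyl arm on C9 and the ketone on C7, via alkenyllithium 11 (not isolated), via tertiary carbinol 12 (not isolated)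
Conditions: t-BuLi (2.1 equiv), Et2O, −78 °C; CeCl3, THF, −78 °C; then 10; then 1 M HCl, THF, 0 °C
Reagents that add atoms: none
Why: Iodine–lithium exchange with retention, 1,2-addition of the organocerium reagent to the vinylogous ester and acid-induced hydrolysis with allylic transposition (Stork–Danheiser sequence) should join C22 to C9 and move the carbonyl to C7.

Step 8
Reactants: 13 ring A dienone
Product: 14 (R)-allylic alcohol at C7 of the dihydropyran
Conditions: (R)-2-methyl-CBS-oxazaborolidine (0.2 equiv), catecholborane, toluene, −78 °C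
Reagents that add atoms: none
Why: CBS reduction of the cyclic enone, with the alkenyl flank as the large group, should set the C7 carbinol as R; this is the only stereocentre introduced by a chiral reagent.

Step 9
Reactants: 14 (R)-allylic alcohol
Product: 16 N,N-dimethylamide with quaternary C9 (C10 on the ring face that carried the C7 oxygen), via ketene N,O-acetal 15 (not isolated)
Conditions: CH3C(OMe)2NMe2, xylene, 140 °C
Reagents that add atoms: N,N-dimethylacetamide dimethyl acetal, CC(OC)(OC)N(C)C
Why: Eschenmoser–Claisen rearrangement under neutral conditions: the ketene N,O-acetal on O–C7 rearranges suprafacially across the ring, so C10 bonds to C9 on the face that bore the oxygen, which relays the C7 configuration to the quaternary C9 and leaves the cis C7=C8 alkene of ring A.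

Step 10
Reactants: 16 N,N-dimethylamide
Product: 17 primary alcohol at C11
Conditions: LiEt3BH (4 equiv), THF, 0 °C to rt
Reagents that add atoms: none
Why: Lithium triethylborohydride reduces tertiary amides to primary alcohols with C–N cleavage and leaves the silyl and benzyl ethers untouched.

Step 11
Reactants: 17 primary alcohol
Product: 18 primary iodide at C11
Conditions: I2, PPh3, imidazole, CH2Cl2, 0 °C
Reagents that add atoms: iodine, II
Why: Appel-type iodination of an unhindered primary alcohol proceeds under neutral conditions.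

Step 12
Reactants: 18 primary iodide; 19 tert-butyl methyl malonate
Product: 20 mixed malonate (C12 bearing CO2Me and CO2t-Bu; both C12 epimers)
Conditions: NaH, 19 (3 equiv), THF/DMF, 0 to 60 °C
Reagents that add atoms: none
Why: Malonate alkylation by a primary iodide forms C11–C12; the C12 configuration is irrelevant because this centre is enolised in step 16.

Step 13
Reactants: 20 mixed malonate
Product: 21 malonic half-acid (C13 acid, tert-butyl ester retained; C12 epimers)
Conditions: LiOH, THF/MeOH/H2O, 0 °C; then 1 M HCl to pH 3 at 0 °C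
Reagents that add atoms: lithium hydroxide, [Li+].[OH-]
Why: Saponification selects the methyl ester over the tert-butyl ester, and cold work-up avoids decarboxylation of the half-acid.

Step 14
Reactants: 21 malonic half-acid
Product: 22 hydroxy acid (free C23–OH; C12 epimers)
Conditions: DDQ, CH2Cl2/pH 7 buffer, 0 °C
Reagents that add atoms: none
Why: Oxidative cleavage removes the 4-methoxybenzyl ether selectively, while the silyl ether and the allylic ring ether are far less electron-rich and should survive.

Step 15
Reactants: 22 hydroxy acid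
Product: 23 eight-membered (E)-alkylidene lactone spiro-linked to ring A at C9 (C12 epimers)
Conditions: 2-methyl-6-nitrobenzoic anhydride (1.3 equiv), DMAP (3 equiv), CH2Cl2, rt, syringe-pump addition over 12 h to 1 mM
Reagents that add atoms: none
Why: Shiina macrolactonisation through the mixed anhydride has precedent for eight-membered lactones, and the quaternary C9 and the sp2 centre C22 in the chain lower the transannular strain of ring closure.

Step 16
Reactants: 23 eight-membered lactone
Product: 26 ring B acid (quaternary C12 with C13 acid trans to C20 and tert-butyl ester cis to C20; exocyclic C22=C23), via silyl ketene acetal 24 (not isolated), via trimethylsilyl ester 25 (not isolated)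
Conditions: KN(SiMe3)2 (1.2 equiv), Me3SiCl (2 equiv), THF, −78 °C; then toluene, 80–110 °C; then aqueous citric acid, 0 °C
Reagents that add atoms: none
Why: Proposed new method: the malonate-type lactone is silylated to ketene acetal 24, whose C12=C13 geometry is fixed by the ring (C11 cis to the ring oxygen), and a [3,3]-sigmatropic shift then bonds C12 to the exocyclic alkene carbon C21 while O–C23 breaks; the closest known reaction is the Ireland–Claisen ring contraction of macrocyclic allylic lactones, here moved to an eight-membered lactone with an exocyclic alkene. Ring B (C9–C10–C11–C12–C21–C22) closes in a six-membered mode through a bicyclo[3.3.1]-like array that shares C12, C21 and C22 with the six-atom pericyclic ring, the topology of a type-2 intramolecular carbonyl-ene cyclisation, and the contraction releases medium-ring strain. C12 is set because the lactone carbonyl C13 stays inside the pericyclic ring and so ends trans to C20, with the tert-butyl ester cis to C20. C21 follows from the (E)-alkene, which holds C20 equatorial in the pericyclic chair. The selectivity still needed is the fold of the lactone relative to C9, and the spiro centre should secure it by placing its small sp2 arm C8, not the CMe2 carbon C2, in the axial site that is 1,3 to C20. Ring A has no carbonyl and no other acidic hydrogen competes, and the two silyl ketene acetal regioisomers of the malonate interconvert by silyl shift, so only heat is needed.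

Step 17
Reactants: 26 ring B acid
Product: 28 C13 aldehyde, via acid chloride 27 (not isolated)
Conditions: 1-chloro-N,N,2-trimethylprop-1-en-1-amine, CH2Cl2, 0 °C; then LiAlH(OtBu)3, THF, −78 °C
Reagents that add atoms: none
Why: Neutral acid chloride formation spares the tert-butyl ester, and the hindered alkoxyaluminium hydride reduces an acid chloride only as far as the aldehyde without touching ester or alkenes.

Step 18
Reactants: 29 2-bromopentan-3-one
Product: 31 2-(triphenylphosphoranylidene)pentan-3-one, via phosphonium bromide 30 (not isolated)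
Conditions: PPh3, toluene, 80 °C; then 2 M NaOH, CH2Cl2
Reagents that add atoms: triphenylphosphine, c1ccc(cc1)P(c1ccccc1)c1ccccc1
Why: Displacement of the α-bromide by the phosphine and deprotonation give the stabilised ylide that carries C14, C15, C16, C18 and C19.

Step 19
Reactants: 28 C13 aldehyde; 31 stabilised ylide
Product: 32 (E)-enone C13=C14(Me)–C16(=O)–Et on C12
Conditions: 31 (2 equiv), toluene, 100 °C
Reagents that add atoms: none
Why: Wittig olefination of the non-enolisable neopentyl aldehyde with a stabilised ylide should form C13=C14 cleanly as the (E)-enone.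

Step 20
Reactants: 32 (E)-enone
Product: 33 saturated ethyl ketone (C13 as CH2; C14 epimers)
Conditions: [(Ph3P)CuH]6 (0.4 equiv), benzene, rt; then aqueous NH4Cl
Reagents that add atoms: none
Why: The hexameric copper hydride (Stryker's reagent) adds hydride only to the enone β-carbon C13 and leaves the isolated alkenes and the ester alone; the C14 configuration is lost again in step 27.

Step 21
Reactants: 33 saturated ethyl ketone
Product: 34 bridged γ-lactone C25(=O)–O24–C22 (6-oxabicyclo[3.2.1]octan-7-one on ring B; C22 methyl trans to the lactone oxygen)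
Conditions: [N,N′-bis(3,5-di-tert-butylsalicylidene)-1,2-cyclohexanediaminato]cobalt (divalent cobalt, 5 mol %), N-fluoro-2,4,6-trimethylpyridinium tetrafluoroborate (1.5 equiv), PhSiH3 (1.5 equiv), PhCF3, rt
Reagents that add atoms: none
Why: Hydrogen-atom transfer from a cobalt hydride to C23 of the 1,1-disubstituted alkene, oxidation of the tertiary radical and capture by the ester carbonyl with loss of isobutene (radical–polar crossover hydrolactonisation) should give the lactone; it can only span C12 and C22 on the face of C25, so O24 is set cis to C25 and C20 and C23 becomes the methyl group.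

Step 22
Reactants: 34 bridged γ-lactone
Product: 35 ring D 2-methyl-1,3-dione (C16 and C25 carbonyls; free tertiary C22–OH)
Conditions: KOtBu (2.5 equiv), THF, 0 °C to rt; then aqueous NH4Cl
Reagents that add atoms: none
Why: Dieckmann-type acyl transfer: the ketone enolate at C18 attacks the strained lactone carbonyl C25, closing the six-membered ring D as its stabilised dione enolate and releasing the C22 alkoxide with its configuration intact.

Step 23
Reactants: 35 ring D dione
Product: 36 bis(triethylsilyl) derivative (vinylogous silyl ester with OSiEt3 on C16 and ketone at C25; C22–OSiEt3)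
Conditions: Et3SiOTf (2.5 equiv), Et3N, CH2Cl2, −78 to 0 °C
Reagents that add atoms: triethylsilyl trifluoromethanesulfonate, CC[Si](CC)(CC)OS(=O)(=O)C(F)(F)F
Why: Silylation caps the tertiary alcohol and the less hindered enol oxygen at C16, as in the etherification of 4,4-disubstituted 1,3-diones, leaving the carbonyl beside the spiro centre for the next addition.

Step 24
Reactants: 37 (tributylstannyl)methanol
Product: 38 tributyl[(1-ethoxyethoxy)methyl]stannane
Conditions: ethyl vinyl ether, pyridinium p-toluenesulfonate (cat.), CH2Cl2, rt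
Reagents that add atoms: ethyl vinyl ether, C=COCC
Why: Acid-catalysed acetalisation of the primary alcohol gives the known precursor of an α-alkoxymethyl anion.

Step 25
Reactants: 36 bis(triethylsilyl) derivative; 38 stannane
Product: 41 ring D enone C16(=O)–C18(Me)=C25 with C26H2OH on C25 (C22–OSiEt3 retained), via [(1-ethoxyethoxy)methyl]lithium 39 (not isolated), via tertiary carbinol 40 (not isolated)
Conditions: n-BuLi, THF, −78 °C; CeCl3, −78 °C; then 36; then 1 M HCl, THF, 0 °C, 20 min
Reagents that add atoms: none
Why: Tin–lithium exchange gives the alkoxymethyl nucleophile, which adds to the C25 ketone; dilute acid then hydrolyses the enol silyl ether with allylic transposition (Stork–Danheiser) and removes the acetal, so C26 arrives as a free primary alcohol that lies trans to C16 and cannot form a hemiketal.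

Step 26
Reactants: 41 hydroxymethyl enone; 42 propiolic acid
Product: 43 propiolate ester on O27
Conditions: dicyclohexylcarbodiimide, DMAP (5 mol %), CH2Cl2, −20 °C
Reagents that add atoms: none
Why: Carbodiimide esterification acylates only the primary allylic alcohol, and the low temperature limits amine addition to the ynoate.

Step 27
Reactants: 43 propiolate ester
Product: 46 cage ketone diol (bicyclo[2.2.2]octenone fused to the unsaturated γ-lactone; C20–OH and C22–OH free; C18 epimers), via silyloxydiene 44 (not isolated), via cycloadduct silyl enol ether 45 (not isolated)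
Conditions: Me3SiOTf, i-Pr2NEt, CH2Cl2, −78 to 0 °C; then toluene, 130 °C, sealed tube; then Bu4NF, THF, rt
Reagents that add atoms: none
Why: Soft enolisation gives the cross-conjugated silyloxydiene C14=C16(OSiMe3)–C18=C25, the only dienol ether that can reach the tethered ynoate, and an intramolecular Diels–Alder reaction then joins C14 to C31 and C25 to C30, closing ring E and the γ-lactone; the bulkier C21 branch of the spiro centre sits pseudo-axial to avoid the C26 substituent and shields its face, so the ynoate should add anti to it and set C14 and C25, after which fluoride removes all three silyl groups.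

Step 28
Reactants: 46 cage ketone diol
Product: 47 primary iodide at C20
Conditions: I2, PPh3, imidazole, CH2Cl2, 0 °C
Reagents that add atoms: iodine, II
Why: Appel-type iodination converts the primary alcohol only, since the tertiary C22 alcohol does not react under these conditions.

Step 29
Reactants: 47 primary iodide
Product: 48 hexacyclic enone lactone with ring C closed (C18 quaternary; ring A still the dihydropyran; C30=C31)
Conditions: KN(SiMe3)2 (2.2 equiv), THF, −78 to 0 °C; then aqueous NH4Cl
Reagents that add atoms: none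
Why: The C16 ketone can enolise only towards C18 because C14 is a quaternary bridgehead, and 5-exo-tet alkylation by the tethered C20 iodide, which reaches C18 from one face only, should close ring C and set C18 whatever its configuration in 47.

Step 30
Reactants: 48 hexacyclic enone lactone
Product: 49 β-silyl lactone (PhMe2Si on C31 on the side of the C16 ketone bridge; H30 on the side of the C13 bridge)
Conditions: PhMe2Si–Bpin (1.5 equiv), CuCl (10 mol %), NaOtBu (20 mol %), 1,3-bis(2,6-diisopropylphenyl)imidazolium chloride (10 mol %), MeOH (4 equiv), THF, 0 °C to rt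
Reagents that add atoms: (dimethylphenylsilyl)boronic acid pinacol ester, CC1(C)OB(OC1(C)C)[Si](C)(C)c1ccccc1
Why: Copper-catalysed conjugate silyl transfer to the strained unsaturated lactone should deliver silicon to C31 from the face flanked by the flat C16 carbonyl bridge, not the C13 methylene bridge, and protonation of the copper enolate at C30 anti to the new silyl group then places C28 cis to it.

Step 31
Reactants: 49 β-silyl lactone
Product: 50 ring A α,β-unsaturated δ-lactone (C5 carbonyl) with the C31 silane retained
Conditions: CrO3, 3,5-dimethylpyrazole, CH2Cl2, −20 °C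
Reagents that add atoms: chromium trioxide, O=[Cr](=O)=O
Why: Allylic oxidation by the hexavalent chromium–pyrazole complex converts 3,6-dihydro-2H-pyrans into unsaturated δ-lactones; C5 is the only doubly activated methylene, and the secondary oxygen at C31 is still masked as the silane.

Step 32
Reactants: 50 silyl bis-lactone
Product: 51 CNP0360620.2 (target)
Conditions: KBr, peracetic acid (32% in AcOH), NaOAc, AcOH, rt
Reagents that add atoms: peracetic acid, CC(=O)OO
Why: Fleming–Tamao oxidation: ipso-bromodesilylation of the phenyl group and peracid-induced migration of C31 from silicon to oxygen replace silicon by hydroxyl with retention, giving the C31 carbinol cis to C28 without touching the electron-poor enoate or the hindered ketone.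

**Compound list**
1 | but-2-yne-1,4-diol | OCC#CCO | starting material
2 | 4-[(4-methoxybenzyl)oxy]but-2-yn-1-ol | OCC#CCOCc1ccc(OC)cc1 | intermediate
3 | sodium cyclic alkenylalanate (Al on C22 and on the C20 oxygen) | [Na+].COCCO[Al-]1(OCCOC)OCC=C1COCc1ccc(OC)cc1 | intermediate
4 | (Z)-3-iodo-4-[(4-methoxybenzyl)oxy]but-2-en-1-ol | OC/C=C(\I)COCc1ccc(OC)cc1 | intermediate
5 | (Z)-tert-butyl{[3-iodo-4-(4-methoxybenzyloxy)but-2-en-1-yl]oxy}diphenylsilane | CC(C)(C)[Si](c1ccccc1)(c1ccccc1)OC/C=C(\I)COCc1ccc(OC)cc1 | intermediate
6 | 3-hydroxy-3-methylbutan-2-one | CC(=O)C(C)(C)O | starting material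
7 | ethyl diazoacetate | CCOC(=O)C=[N+]=[N-] | starting material
8 | ethyl 2-[(2-methyl-3-oxobutan-2-yl)oxy]acetate | CCOC(=O)COC(C)(C)C(C)=O | intermediate
9 | 2,2-dimethyl-2H-pyran-3,5(4H,6H)-dione | CC1(C)OCC(=O)CC1=O | intermediate
10 | 5-methoxy-2,2-dimethyl-2H-pyran-3(6H)-one | COC1=CC(=O)C(C)(C)OC1 | intermediate
11 | alkenyllithium (Li on C22, cis to C20) | [Li]/C(COCc1ccc(OC)cc1)=C\CO[Si](c1ccccc1)(c1ccccc1)C(C)(C)C | intermediate
12 | tertiary carbinol at C9 (1,2-adduct to 10) | COC1=CC(O)(/C(COCc2ccc(OC)cc2)=C\CO[Si](c2ccccc2)(c2ccccc2)C(C)(C)C)C(C)(C)OC1 | intermediate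
13 | 6,6-dimethyl-2H-pyran-3(6H)-one bearing on C5 (C9 of the target) the (E)-4-(tert-butyldiphenylsilyloxy)-1-(4-methoxybenzyloxy)but-2-en-2-yl arm | O=C1COC(C)(C)C(/C(COCc2ccc(OC)cc2)=C\CO[Si](c2ccccc2)(c2ccccc2)C(C)(C)C)=C1 | intermediate
14 | (3R)-allylic alcohol (C7 carbinol) of 13 | O[C@H]1COC(C)(C)C(/C(COCc2ccc(OC)cc2)=C\CO[Si](c2ccccc2)(c2ccccc2)C(C)(C)C)=C1 | intermediate
15 | ketene N,O-acetal on the C7 oxygen of 14 | C=C(N(C)C)O[C@H]1COC(C)(C)C(/C(COCc2ccc(OC)cc2)=C\CO[Si](c2ccccc2)(c2ccccc2)C(C)(C)C)=C1 | intermediate
16 | N,N-dimethylamide: ring A 3,6-dihydro-2H-pyran with quaternary C9 bearing CH2C(O)NMe2 and the (E)-alkenyl arm | CC1(C)OCC=C[C@@]1(CC(=O)N(C)C)/C(COCc2ccc(OC)cc2)=C\CO[Si](c2ccccc2)(c2ccccc2)C(C)(C)C | intermediate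
17 | primary alcohol (C9–CH2CH2OH) | CC1(C)OCC=C[C@@]1(CCO)/C(COCc2ccc(OC)cc2)=C\CO[Si](c2ccccc2)(c2ccccc2)C(C)(C)C | intermediate
18 | primary iodide (C9–CH2CH2I) | CC1(C)OCC=C[C@@]1(CCI)/C(COCc2ccc(OC)cc2)=C\CO[Si](c2ccccc2)(c2ccccc2)C(C)(C)C | intermediate
19 | tert-butyl methyl malonate | COC(=O)CC(=O)OC(C)(C)C | starting material
20 | mixed malonate (C12 with CO2Me and CO2t-Bu; C12 epimers) | CC1(C)OCC=C[C@@]1(CCC(C(=O)OC)C(=O)OC(C)(C)C)/C(COCc2ccc(OC)cc2)=C\CO[Si](c2ccccc2)(c2ccccc2)C(C)(C)C | intermediate
21 | malonic half-acid (C13 acid; C12 epimers) | CC1(C)OCC=C[C@@]1(CCC(C(=O)O)C(=O)OC(C)(C)C)/C(COCc2ccc(OC)cc2)=C\CO[Si](c2ccccc2)(c2ccccc2)C(C)(C)C | intermediate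
22 | hydroxy acid (C23–OH free; C12 epimers) | CC1(C)OCC=C[C@@]1(CCC(C(=O)O)C(=O)OC(C)(C)C)/C(CO)=C\CO[Si](c2ccccc2)(c2ccccc2)C(C)(C)C | intermediate
23 | eight-membered (E)-alkylidene lactone spiro-linked to ring A, tert-butyl ester on C12 (C12 epimers) | CC1(C)OCC=C[C@]12CCC(C(=O)OC(C)(C)C)C(=O)OC/C2=C/CO[Si](c3ccccc3)(c3ccccc3)C(C)(C)C | intermediate
24 | trimethylsilyl ketene acetal of 23 (C12=C13, C11 cis to the ring oxygen) | CC1(C)OCC=C[C@]12CC/C(C(=O)OC(C)(C)C)=C(/O[Si](C)(C)C)OC/C2=C/CO[Si](c3ccccc3)(c3ccccc3)C(C)(C)C | intermediate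
25 | trimethylsilyl ester of 26 | CC1(C)OCC=C[C@]12CC[C@](C(=O)OC(C)(C)C)(C(=O)O[Si](C)(C)C)[C@@H](CO[Si](c3ccccc3)(c3ccccc3)C(C)(C)C)C2=C | intermediate
26 | ring B acid: C12 quaternary (C13 acid trans to C20, tert-butyl ester cis to C20), C21 with CH2OSi, exocyclic C22=C23 | CC1(C)OCC=C[C@]12CC[C@](C(=O)OC(C)(C)C)(C(=O)O)[C@@H](CO[Si](c3ccccc3)(c3ccccc3)C(C)(C)C)C2=C | intermediate
27 | acid chloride of 26 | CC1(C)OCC=C[C@]12CC[C@](C(=O)OC(C)(C)C)(C(Cl)=O)[C@@H](CO[Si](c3ccccc3)(c3ccccc3)C(C)(C)C)C2=C | intermediate
28 | C13 aldehyde | CC1(C)OCC=C[C@]12CC[C@](C(=O)OC(C)(C)C)(C=O)[C@@H](CO[Si](c3ccccc3)(c3ccccc3)C(C)(C)C)C2=C | intermediate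
29 | 2-bromopentan-3-one | CCC(=O)C(C)Br | starting material
30 | (3-oxopentan-2-yl)triphenylphosphonium bromide | CCC(=O)C(C)[P+](c1ccccc1)(c1ccccc1)c1ccccc1.[Br-] | intermediate
31 | 2-(triphenylphosphoranylidene)pentan-3-one | CCC(=O)C(C)=P(c1ccccc1)(c1ccccc1)c1ccccc1 | intermediate
32 | (E)-enone C13=C14(Me)–C(=O)Et on C12 | CC1(C)OCC=C[C@]12CC[C@](C(=O)OC(C)(C)C)(/C=C(\C)C(=O)CC)[C@@H](CO[Si](c3ccccc3)(c3ccccc3)C(C)(C)C)C2=C | intermediate
33 | saturated ethyl ketone (C14 epimers) | CC1(C)OCC=C[C@]12CC[C@](C(=O)OC(C)(C)C)(CC(C)C(=O)CC)[C@@H](CO[Si](c3ccccc3)(c3ccccc3)C(C)(C)C)C2=C | intermediate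
34 | bridged γ-lactone C25(=O)–O–C22 with C22 methyl (C14 epimers) | CC1(C)OCC=C[C@]12CC[C@@]3(CC(C)C(=O)CC)C(=O)O[C@]2(C)[C@@H]3CO[Si](c4ccccc4)(c4ccccc4)C(C)(C)C | intermediate
35 | ring D 2-methyl-1,3-dione with free C22–OH (C14 and C18 epimers, enolisable) | CC1(C)OCC=C[C@]12CC[C@]3(CC(C)C(=O)C(C)C3=O)[C@@H](CO[Si](c4ccccc4)(c4ccccc4)C(C)(C)C)[C@@]2(C)O | intermediate
36 | vinylogous triethylsilyl ester (OSiEt3 on C16, ketone at C25) with C22–OSiEt3 | CC1(C)OCC=C[C@]12CC[C@]3(CC(C)C(O[Si](CC)(CC)CC)=C(C)C3=O)[C@@H](CO[Si](c4ccccc4)(c4ccccc4)C(C)(C)C)[C@@]2(C)O[Si](CC)(CC)CC | intermediate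
37 | (tributylstannyl)methanol | CCCC[Sn](CCCC)(CCCC)CO | starting material
38 | tributyl[(1-ethoxyethoxy)methyl]stannane | CCCC[Sn](CCCC)(CCCC)COC(C)OCC | intermediate
39 | [(1-ethoxyethoxy)methyl]lithium | [Li]COC(C)OCC | intermediate
40 | tertiary carbinol at C25 (adduct of 39 to 36) | CC1(C)OCC=C[C@]12CC[C@]3(CC(C)C(O[Si](CC)(CC)CC)=C(C)C3(O)COC(C)OCC)[C@@H](CO[Si](c4ccccc4)(c4ccccc4)C(C)(C)C)[C@@]2(C)O[Si](CC)(CC)CC | intermediate
41 | ring D enone C16(=O)–C18(Me)=C25(CH2OH), C22–OSiEt3 (C14 epimers) | CC1(C)OCC=C[C@]12CC[C@]3(CC(C)C(=O)C(C)=C3CO)[C@@H](CO[Si](c4ccccc4)(c4ccccc4)C(C)(C)C)[C@@]2(C)O[Si](CC)(CC)CC | intermediate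
42 | propiolic acid | OC(=O)C#C | starting material
43 | propiolate ester of 41 on O27 | CC1(C)OCC=C[C@]12CC[C@]3(CC(C)C(=O)C(C)=C3COC(=O)C#C)[C@@H](CO[Si](c4ccccc4)(c4ccccc4)C(C)(C)C)[C@@]2(C)O[Si](CC)(CC)CC | intermediate
44 | silyloxydiene C14=C16(OSiMe3)–C18=C25 carrying the propiolate | CC1(C)OCC=C[C@]12CC[C@]3(CC(C)=C(O[Si](C)(C)C)C(C)=C3COC(=O)C#C)[C@@H](CO[Si](c4ccccc4)(c4ccccc4)C(C)(C)C)[C@@]2(C)O[Si](CC)(CC)CC | intermediate
45 | Diels–Alder adduct: bicyclo[2.2.2]octadiene with enol silyl ether C16=C18 and fused unsaturated γ-lactone | CC1(C)OCC=C[C@]12CC[C@]3(C[C@@]4(C)C=C5C(=O)OC[C@@]35C(C)=C4O[Si](C)(C)C)[C@@H](CO[Si](c6ccccc6)(c6ccccc6)C(C)(C)C)[C@@]2(C)O[Si](CC)(CC)CC | intermediate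
46 | cage ketone diol (C16 ketone, C30=C31 lactone, C20–OH, C22–OH; C18 epimers) | CC1(C)OCC=C[C@]12CC[C@]3(C[C@@]4(C)C=C5C(=O)OC[C@@]35C(C)C4=O)[C@@H](CO)[C@@]2(C)O | intermediate
47 | C20 iodide of 46 (C18 epimers) | CC1(C)OCC=C[C@]12CC[C@]3(C[C@@]4(C)C=C5C(=O)OC[C@@]35C(C)C4=O)[C@@H](CI)[C@@]2(C)O | intermediate
48 | hexacyclic enone lactone: ring C closed, C30=C31, ring A as dihydropyran | CC1(C)OCC=C[C@]12CC[C@]13C[C@]4(C)C(=O)[C@](C)(C[C@H]1[C@@]2(C)O)[C@]31COC(=O)C1=C4 | intermediate
49 | β-silyl lactone: PhMe2Si on C31 cis to C28, configuration of the target at C30 and C31 | CC1(C)OCC=C[C@]12CC[C@]13C[C@]4(C)C(=O)[C@](C)(C[C@H]1[C@@]2(C)O)[C@]31COC(=O)[C@H]1[C@H]4[Si](C)(C)c1ccccc1 | intermediate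
50 | silyl bis-lactone: ring A oxidised to the α,β-unsaturated δ-lactone | CC1(C)OC(=O)C=C[C@]12CC[C@]13C[C@]4(C)C(=O)[C@](C)(C[C@H]1[C@@]2(C)O)[C@]31COC(=O)[C@H]1[C@H]4[Si](C)(C)c1ccccc1 | intermediate
51 | CNP0360620.2 | CC1(C)OC(=O)C=C[C@]12CC[C@]13C[C@]4(C)C(=O)[C@](C)(C[C@H]1[C@@]2(C)O)[C@]31COC(=O)[C@H]1[C@H]4O | target

**Totals**
Total step count: 32.
Longest linear sequence: 27 steps (steps 4–17, 19–23 and 25–32).

**Steps most likely to fail**

Step 16. The ketene acetal may fail to reach the bridged transition state within the eight-membered ring, returning lactone on work-up, or may fold without regard to C9. The fallback uses known open-chain chemistry and sets out from iodide 18. DDQ removes the 4-methoxybenzyl group to give the iodo allylic alcohol F1. Carbodiimide esterification with tert-butyl hydrogen malonate gives the open-chain allyl tert-butyl malonate F2. Its bis-silyl ketene acetal (Me3SiOTf, i-Pr2NEt, then toluene, 90 °C) undergoes the established acyclic ester-enolate Claisen rearrangement, forming C12–C21 and the C22=C23 methylene in the seco acid F3. LiN(i-Pr)2 (2.2 equiv) then generates the dianion, whose 6-exo alkylation by the C11 iodide closes ring B and returns to the route at 26. The ring no longer dictates C12 and C21 here, so the diastereomers of 26 would have to be separated.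

Step 15. Closure of the medium ring may lose out to oligomerisation, or the activated malonic half-acid may decompose through a ketene. The fallback sets out from hydroxy acid 22 and returns directly at lactone 23 by Mitsunobu macrolactonisation (PPh3, diisopropyl azodicarboxylate, toluene, high dilution). This activates the allylic C23 alcohol instead of the acid and closes the ring by carboxylate attack on carbon; it makes no new compound (F0).

Step 27. The ester tether may disfavour the folded conformer so that the ynoate polymerises before it cyclises, or the diene may be attacked from the wrong face. The fallback sets out from hydroxymethyl enone 41. Exhaustive silylation (Me3SiOTf, Et3N) gives the silyloxydiene with a silylated C26 hydroxyl F4. An intermolecular Diels–Alder reaction with methyl propiolate (toluene, 110 °C, the electronically matched orientation joining C14 to C31 and C25 to C30) gives the bicyclic methyl ester F5. Bu4NF then removes the silyl groups, and the freed C26 hydroxyl closes the γ-lactone onto the C28 methyl ester, returning to the route at 46.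

**Further compounds**
F1 | step 16 | iodo allylic alcohol (18 without the 4-methoxybenzyl group) | CC1(C)OCC=C[C@@]1(CCI)/C(CO)=C\CO[Si](c2ccccc2)(c2ccccc2)C(C)(C)C
F2 | step 16 | open-chain allyl tert-butyl malonate with pendant C11 iodide | CC1(C)OCC=C[C@@]1(CCI)/C(COC(=O)CC(=O)OC(C)(C)C)=C\CO[Si](c2ccccc2)(c2ccccc2)C(C)(C)C
F3 | step 16 | seco acid after open-chain Claisen rearrangement (C12–C21 formed, C22=C23 methylene, C11 iodide; C12 and C21 unassigned) | CC1(C)OCC=C[C@@]1(CCI)C(=C)C(CO[Si](c2ccccc2)(c2ccccc2)C(C)(C)C)C(C(=O)O)C(=O)OC(C)(C)C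
F0 | step 15 | none | none
F4 | step 27 | silyloxydiene of 41 with C26–OSiMe3 | CC1(C)OCC=C[C@]12CC[C@]3(CC(C)=C(O[Si](C)(C)C)C(C)=C3CO[Si](C)(C)C)[C@@H](CO[Si](c4ccccc4)(c4ccccc4)C(C)(C)C)[C@@]2(C)O[Si](CC)(CC)CC
F5 | step 27 | intermolecular cycloadduct: bicyclo[2.2.2]octadiene with CO2Me on C30 and CH2OSiMe3 on C25 | CC1(C)OCC=C[C@]12CC[C@]3(C[C@@]4(C)C=C(C(=O)OC)[C@]3(CO[Si](C)(C)C)C(C)=C4O[Si](C)(C)C)[C@@H](CO[Si](c5ccccc5)(c5ccccc5)C(C)(C)C)[C@@]2(C)O[Si](CC)(CC)CC
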